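**Plan**

- Eremophilane numbering is used. Ring A is C10, C1, C2, C3 (acyloxy carbon), C4 (methyl C15), C5 (methyl C14). Ring B is C5, C6, C7 (carbinol carrying C11–C13), C8 (ketone), C9, C10.
- Enabling feature: C1=C2 is the only ring A bond lying between the dienone carbon C10 and the allylic ester carbon C3. Cutting it by retro-metathesis leaves one vinyl group on each and changes nothing else.
- Further cuts, in order: the C3–O acyl bond; C13–OAc, C7–OH and C7–C11 (from acetone); the C10 vinyl group with carbonyl transposition; C3–C2 (vinyl addition to a C3 aldehyde); C4–C5 (allylation of a C5 enolate); C5–C14.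
- Forward: ring B is bought as 3-ethoxycyclohex-2-en-1-one and never opened. The C5 chain, the C10 vinyl group and the C7 ketol are added in that order, the acid (four steps from (R)-2-methylbutanoic acid) is attached, and ring A closes last.
- Stereochemistry: C4 and C5 come from an Ir-catalysed crotylation (catalyst control), C3 from Felkin–Anh addition next to C4, C7 from hydroxylation of a dienolate on the face away from the C5 chain, and C6′ of the acyl group from the chiral pool.

Key step: step 18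

Remark: the (Sa,S,S) antipode of the phosphoramidite in step 2 assumes that the usual sense of induction of this catalyst family holds for the crotyl electrophile; if it is reversed, the (Ra,R,R) ligand is used.
Remark: metal enolates and alkoxides formed by deprotonation are treated as salts of the numbered compounds and carry no number of their own.

**Route**

Step 1
Reactants: 1 3-ethoxycyclohex-2-en-1-one
Product: 2 (6RS)-3-ethoxy-6-methylcyclohex-2-en-1-one
Conditions: LDA, THF, −78 °C; MeI, −78 → 0 °C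
Reagents that add atoms: iodomethane, CI
Why: Kinetic deprotonation of a vinylogous ester takes place at the α′-carbon (Stork–Danheiser alkylation), so the methyl group (C14) should enter next to the carbonyl; the new centre is racemic and is erased by the next enolisation.

Step 2
Reactants: 2 (6RS)-3-ethoxy-6-methylcyclohex-2-en-1-one; 3 (E)-but-2-en-1-yl methyl carbonate
Product: 4 (6S)-6-[(2R)-but-3-en-2-yl]-3-ethoxy-6-methylcyclohex-2-en-1-one
Conditions: LDA, THF, −78 °C; then 3, [Ir(cod)Cl]2 (2 mol %), (Sa,S,S)-BINOL bis(1-phenylethyl)amine phosphoramidite (4 mol %), THF, −78 → 0 °C; then H2O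
Reagents that add atoms: none
Why: In this iridium-catalysed allylic alkylation of a prochiral ketone enolate the cyclometalated Ir–phosphoramidite allyl complex should be attacked at its methyl-bearing terminus (branched selectivity), the ligand fixing the allyl carbon (C4) and the enolate face being selected in the same transition state to set the quaternary C5.

Step 3
Reactants: 4 (6S)-6-[(2R)-but-3-en-2-yl]-3-ethoxy-6-methylcyclohex-2-en-1-one
Product: 6 (2S)-2-[(1S)-4-ethoxy-1-methyl-2-oxocyclohex-3-en-1-yl]propanal, via vicinal diol 5 (not isolated)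
Conditions: OsO4 (2 mol %), NaIO4, 2,6-lutidine, dioxane/H2O 3:1, rt
Reagents that add atoms: osmium tetroxide, O=[Os](=O)(=O)=O; sodium periodate, [Na+].[O-]I(=O)(=O)=O
Why: In this Lemieux–Johnson cleavage the monosubstituted alkene should be dihydroxylated faster than the trisubstituted, carbonyl-conjugated alkene of the vinylogous ester, and the lutidine buffer should keep the α-centre (C4) of the aldehyde from epimerising.

Step 4
Reactants: 6 (2S)-2-[(1S)-4-ethoxy-1-methyl-2-oxocyclohex-3-en-1-yl]propanal; 7 vinylmagnesium bromide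
Product: 8 (6S)-3-ethoxy-6-[(2S,3S)-3-hydroxypent-4-en-2-yl]-6-methylcyclohex-2-en-1-one
Conditions: 7 (1.2 equiv), THF, −78 °C; then H2O
Reagents that add atoms: none
Why: The Grignard reagent should add to the aldehyde well before the far less electrophilic vinylogous ester carbonyl, and Felkin–Anh control (quaternary C5 as the large group anti to the incoming vinyl) gives the 3,4-syn carbinol, which is (3S).

Step 5
Reactants: 8 (6S)-3-ethoxy-6-[(2S,3S)-3-hydroxypent-4-en-2-yl]-6-methylcyclohex-2-en-1-one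
Product: 9 (6S)-6-[(2S,3S)-3-[(tert-butyldimethylsilyl)oxy]pent-4-en-2-yl]-3-ethoxy-6-methylcyclohex-2-en-1-one
Conditions: TBSOTf, 2,6-lutidine, CH2Cl2, −78 → 0 °C
Reagents that add atoms: tert-butyldimethylsilyl trifluoromethanesulfonate, CC(C)(C)[Si](C)(C)OS(=O)(=O)C(F)(F)F
Why: Silyl triflate with a hindered pyridine base is the standard silylation of a hindered secondary alcohol, and the ether is needed to carry C3 through the organometallic, enolate and acylation steps that follow.

Step 6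
Reactants: 9 (6S)-6-[(2S,3S)-3-[(tert-butyldimethylsilyl)oxy]pent-4-en-2-yl]-3-ethoxy-6-methylcyclohex-2-en-1-one; 7 vinylmagnesium bromide
Product: 11 (4S)-4-[(2S,3S)-3-[(tert-butyldimethylsilyl)oxy]pent-4-en-2-yl]-3-ethenyl-4-methylcyclohex-2-en-1-one, via tertiary allylic alcohol 10 (not isolated)
Conditions: 7 (3 equiv), CeCl3, THF, −78 → 0 °C; then 1 M aq. HCl, 0 °C
Reagents that add atoms: water, O
Why: In this Stork–Danheiser sequence the organocerium reagent should add 1,2 to the hindered carbonyl (C10), and cold dilute acid then ionises the doubly allylic alcohol and hydrolyses the enol ether with carbonyl transposition to C8, conditions a secondary TBS ether should survive.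

Step 7
Reactants: 11 (4S)-4-[(2S,3S)-3-[(tert-butyldimethylsilyl)oxy]pent-4-en-2-yl]-3-ethenyl-4-methylcyclohex-2-en-1-one
Product: 12 (4S,6RS)-4-[(2S,3S)-3-[(tert-butyldimethylsilyl)oxy]pent-4-en-2-yl]-3-ethenyl-6-(2-hydroxypropan-2-yl)-4-methylcyclohex-2-en-1-one
Conditions: LDA, THF, −78 °C; ZnCl2; acetone, −78 → −40 °C; then H2O
Reagents that add atoms: acetone, CC(C)=O
Why: C7 is the only enolisable position (C5 is quaternary and C1 is sp2), so the kinetic enolate forms there, and its zinc form should undergo the aldol addition to acetone without retro-aldol; the C7 configuration is irrelevant because the next step removes it.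

Step 8
Reactants: 12 (4S,6RS)-4-[(2S,3S)-3-[(tert-butyldimethylsilyl)oxy]pent-4-en-2-yl]-3-ethenyl-6-(2-hydroxypropan-2-yl)-4-methylcyclohex-2-en-1-one
Product: 14 (4S)-4-[(2S,3S)-3-[(tert-butyldimethylsilyl)oxy]pent-4-en-2-yl]-3-ethenyl-4-methyl-6-(propan-2-ylidene)cyclohex-2-en-1-one, via tertiary mesylate 13 (not isolated)
Conditions: MsCl, Et3N, CH2Cl2, 0 °C; then DBU, rt
Reagents that add atoms: none
Why: Sulfene-type mesylation of the tertiary alcohol followed by E1cB elimination through the C7 enolate should give the conjugated isopropylidene ketone under basic conditions that spare the allylic silyl ether.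

Step 9
Reactants: 14 (4S)-4-[(2S,3S)-3-[(tert-butyldimethylsilyl)oxy]pent-4-en-2-yl]-3-ethenyl-4-methyl-6-(propan-2-ylidene)cyclohex-2-en-1-one
Product: 15 (4S,6S)-4-[(2S,3S)-3-[(tert-butyldimethylsilyl)oxy]pent-4-en-2-yl]-3-ethenyl-6-hydroxy-4-methyl-6-(prop-1-en-2-yl)cyclohex-2-en-1-one
Conditions: KHMDS, THF, −78 → −30 °C; then 2-(phenylsulfonyl)-3-phenyloxaziridine, −78 °C; then H2O
Reagents that add atoms: 2-(phenylsulfonyl)-3-phenyloxaziridine, O=S(=O)(c1ccccc1)N1OC1c1ccccc1
Why: γ-Deprotonation gives an extended enolate that oxygen electrophiles attack at the α-carbon (deconjugative α-hydroxylation of a dienolate), so the C11=C12 methylene and the C7 carbinol form together, and the oxidant should approach C7 on the face opposite the branched, pseudo-axial C5 side chain, that is on the side of the C14 methyl, which is (7S).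

Step 10
Reactants: 15 (4S,6S)-4-[(2S,3S)-3-[(tert-butyldimethylsilyl)oxy]pent-4-en-2-yl]-3-ethenyl-6-hydroxy-4-methyl-6-(prop-1-en-2-yl)cyclohex-2-en-1-one
Product: 16 (4S,6S)-4-[(2S,3S)-3-[(tert-butyldimethylsilyl)oxy]pent-4-en-2-yl]-3-ethenyl-6-hydroxy-6-(3-hydroxyprop-1-en-2-yl)-4-methylcyclohex-2-en-1-one
Conditions: SeO2 (0.3 equiv), t-BuOOH, CH2Cl2, rt
Reagents that add atoms: selenium dioxide, O=[Se]=O; tert-butyl hydroperoxide, CC(C)(C)OO
Why: Catalytic SeO2 allylic oxidation (ene reaction, then [2,3] shift) should pick the most electron-rich, 1,1-disubstituted alkene, whose only allylic C–H bonds are those of the C13 methyl because C7 is quaternary; the vinyl groups and the dienone are less reactive.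

Step 11
Reactants: 16 (4S,6S)-4-[(2S,3S)-3-[(tert-butyldimethylsilyl)oxy]pent-4-en-2-yl]-3-ethenyl-6-hydroxy-6-(3-hydroxyprop-1-en-2-yl)-4-methylcyclohex-2-en-1-one
Product: 17 2-[(1S,5S)-5-[(2S,3S)-3-[(tert-butyldimethylsilyl)oxy]pent-4-en-2-yl]-4-ethenyl-1-hydroxy-5-methyl-2-oxocyclohex-3-en-1-yl]prop-2-en-1-yl acetate
Conditions: Ac2O, pyridine, DMAP (cat.), CH2Cl2, 0 °C
Reagents that add atoms: acetic anhydride, CC(=O)OC(C)=O
Why: Acyl transfer to the primary allylic alcohol is far faster than to the hindered tertiary C7 hydroxyl, so the monoacetate should form selectively.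

Step 12
Reactants: 17 2-[(1S,5S)-5-[(2S,3S)-3-[(tert-butyldimethylsilyl)oxy]pent-4-en-2-yl]-4-ethenyl-1-hydroxy-5-methyl-2-oxocyclohex-3-en-1-yl]prop-2-en-1-yl acetate
Product: 18 2-[(1S,5S)-4-ethenyl-1-hydroxy-5-[(2S,3S)-3-hydroxypent-4-en-2-yl]-5-methyl-2-oxocyclohex-3-en-1-yl]prop-2-en-1-yl acetate
Conditions: HF·pyridine, pyridine, THF, 0 °C → rt
Reagents that add atoms: none
Why: Buffered fluoride desilylation should free the C3 hydroxyl without touching the allylic acetate, the tertiary ketol or the dienone.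

Step 13
Reactants: 19 (R)-2-methylbutanoic acid
Product: 20 (R)-2-methylbutan-1-ol
Conditions: BH3·THF, THF, 0 °C → rt; then H2O
Reagents that add atoms: none
Why: Borane reduces the carboxylic acid through its acyloxyborane without enolisation, so the stereocentre is kept.

Step 14
Reactants: 20 (R)-2-methylbutan-1-ol
Product: 22 (2E,4R)-2,4-dimethylhex-2-enal, via (R)-2-methylbutanal 21 (not isolated)
Conditions: TEMPO (10 mol %), PhI(OAc)2, CH2Cl2, rt; then Ph3P=C(CH3)CHO, 40 °C
Reagents that add atoms: 2-(triphenylphosphoranylidene)propanal, CC(C=O)=P(c1ccccc1)(c1ccccc1)c1ccccc1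
Why: Nitroxyl-catalysed oxidation gives the volatile, epimerisable aldehyde under near-neutral conditions, and it is trapped in the same flask by an E-selective Wittig reaction with the stabilised ylide.

Step 15
Reactants: 22 (2E,4R)-2,4-dimethylhex-2-enal
Product: 23 ethyl (2E,4E,6R)-4,6-dimethylocta-2,4-dienoate
Conditions: Ph3P=CHCO2Et, CH2Cl2, rt
Reagents that add atoms: ethyl 2-(triphenylphosphoranylidene)acetate, CCOC(=O)C=P(c1ccccc1)(c1ccccc1)c1ccccc1
Why: A Wittig reaction of a stabilised ylide with an enal should give the (2E)-dienoate under neutral conditions that do not touch the allylic stereocentre.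

Step 16
Reactants: 23 ethyl (2E,4E,6R)-4,6-dimethylocta-2,4-dienoate
Product: 24 (2E,4E,6R)-4,6-dimethylocta-2,4-dienoic acid
Conditions: LiOH, THF/MeOH/H2O, rt; then 1 M HCl
Reagents that add atoms: lithium hydroxide, [Li+].[OH-]
Why: Saponification of an unhindered conjugated ester is routine and leaves the diene geometry and the remote stereocentre unchanged.

Step 17
Reactants: 18 2-[(1S,5S)-4-ethenyl-1-hydroxy-5-[(2S,3S)-3-hydroxypent-4-en-2-yl]-5-methyl-2-oxocyclohex-3-en-1-yl]prop-2-en-1-yl acetate; 24 (2E,4E,6R)-4,6-dimethylocta-2,4-dienoic acid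
Product: 25 (3S,4S)-4-[(1S,5S)-5-[3-(acetyloxy)prop-1-en-2-yl]-2-ethenyl-5-hydroxy-1-methyl-4-oxocyclohex-2-en-1-yl]pent-1-en-3-yl (2E,4E,6R)-4,6-dimethylocta-2,4-dienoate
Conditions: DCC, DMAP, CH2Cl2, 0 °C → rt
Reagents that add atoms: none
Why: In this Steglich esterification DMAP-mediated acyl transfer should acylate the secondary allylic C3 hydroxyl, while the tertiary C7 hydroxyl is too hindered to compete.

Step 18
Reactants: 25 (3S,4S)-4-[(1S,5S)-5-[3-(acetyloxy)prop-1-en-2-yl]-2-ethenyl-5-hydroxy-1-methyl-4-oxocyclohex-2-en-1-yl]pent-1-en-3-yl (2E,4E,6R)-4,6-dimethylocta-2,4-dienoate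
Product: 26 (1S,2S,7S,8aS)-7-[3-(acetyloxy)prop-1-en-2-yl]-7-hydroxy-1,8a-dimethyl-6-oxo-1,2,6,7,8,8a-hexahydronaphthalen-2-yl (2E,4E,6R)-4,6-dimethylocta-2,4-dienoate (CNP0160850.1)
Conditions: second-generation Ru 2-isopropoxybenzylidene NHC catalyst (5 mol %), toluene (2 mM), 60 °C
Reagents that add atoms: none
Why: The ruthenium alkylidene should load on the monosubstituted alkene of the allylic ester (C2), undergo [2+2] cycloaddition with the C10 vinyl group and cycloreversion, so that the C1=C2 bond forms and ethene is lost. The closest known reaction type is the ring-closing diene–ene metathesis of a 3-vinylcyclohexenone with a tethered terminal alkene to a fused cyclohexa-1,3-diene. Ring A closes as a six-membered carbocycle by formation of its C1=C2 double bond, the tether C10–C5–C4–C3 holding the two vinyl groups within reach. No stereocentre is formed, and C3, C4, C5 and C7 are spectators. The step needs site selectivity among six C=C bonds: only the two vinyl groups are monosubstituted, the dienoate is electron-poor and more substituted, C9=C10 is a trisubstituted enone alkene, and C11=C12 is 1,1-disubstituted and could only close an anti-Bredt bridged ring. High dilution should suppress cross-metathesis, and the ring-held, conjugated product alkene should not re-open.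

**Compound list**

1 | 3-ethoxycyclohex-2-en-1-one | CCOC1=CC(=O)CCC1 | starting material
2 | (6RS)-3-ethoxy-6-methylcyclohex-2-en-1-one | CCOC1=CC(=O)C(C)CC1 | intermediate
3 | (E)-but-2-en-1-yl methyl carbonate | C/C=C/COC(=O)OC | starting material
4 | (6S)-6-[(2R)-but-3-en-2-yl]-3-ethoxy-6-methylcyclohex-2-en-1-one | CCOC1=CC(=O)[C@@](C)(CC1)[C@H](C)C=C | intermediate
5 | (6S)-6-[(2S,3RS)-3,4-dihydroxybutan-2-yl]-3-ethoxy-6-methylcyclohex-2-en-1-one | CCOC1=CC(=O)[C@@](C)(CC1)[C@H](C)C(O)CO | intermediate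
6 | (2S)-2-[(1S)-4-ethoxy-1-methyl-2-oxocyclohex-3-en-1-yl]propanal | CCOC1=CC(=O)[C@@](C)(CC1)[C@H](C)C=O | intermediate
7 | vinylmagnesium bromide | C=C[Mg]Br | starting material
8 | (6S)-3-ethoxy-6-[(2S,3S)-3-hydroxypent-4-en-2-yl]-6-methylcyclohex-2-en-1-one | CCOC1=CC(=O)[C@@](C)(CC1)[C@H](C)[C@@H](O)C=C | intermediate
9 | (6S)-6-[(2S,3S)-3-[(tert-butyldimethylsilyl)oxy]pent-4-en-2-yl]-3-ethoxy-6-methylcyclohex-2-en-1-one | CCOC1=CC(=O)[C@@](C)(CC1)[C@H](C)[C@@H](O[Si](C)(C)C(C)(C)C)C=C | intermediate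
10 | (1RS,6S)-6-[(2S,3S)-3-[(tert-butyldimethylsilyl)oxy]pent-4-en-2-yl]-3-ethoxy-1-ethenyl-6-methylcyclohex-2-en-1-ol | CCOC1=CC(O)(C=C)[C@@](C)(CC1)[C@H](C)[C@@H](O[Si](C)(C)C(C)(C)C)C=C | intermediate
11 | (4S)-4-[(2S,3S)-3-[(tert-butyldimethylsilyl)oxy]pent-4-en-2-yl]-3-ethenyl-4-methylcyclohex-2-en-1-one | O=C1CC[C@](C)(C(C=C)=C1)[C@H](C)[C@@H](O[Si](C)(C)C(C)(C)C)C=C | intermediate
12 | (4S,6RS)-4-[(2S,3S)-3-[(tert-butyldimethylsilyl)oxy]pent-4-en-2-yl]-3-ethenyl-6-(2-hydroxypropan-2-yl)-4-methylcyclohex-2-en-1-one | CC(C)(O)C1C[C@](C)(C(C=C)=CC1=O)[C@H](C)[C@@H](O[Si](C)(C)C(C)(C)C)C=C | intermediate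
13 | 2-[(1RS,5S)-5-[(2S,3S)-3-[(tert-butyldimethylsilyl)oxy]pent-4-en-2-yl]-4-ethenyl-5-methyl-2-oxocyclohex-3-en-1-yl]propan-2-yl methanesulfonate | CC(C)(OS(C)(=O)=O)C1C[C@](C)(C(C=C)=CC1=O)[C@H](C)[C@@H](O[Si](C)(C)C(C)(C)C)C=C | intermediate
14 | (4S)-4-[(2S,3S)-3-[(tert-butyldimethylsilyl)oxy]pent-4-en-2-yl]-3-ethenyl-4-methyl-6-(propan-2-ylidene)cyclohex-2-en-1-one | CC(C)=C1C[C@](C)(C(C=C)=CC1=O)[C@H](C)[C@@H](O[Si](C)(C)C(C)(C)C)C=C | intermediate
15 | (4S,6S)-4-[(2S,3S)-3-[(tert-butyldimethylsilyl)oxy]pent-4-en-2-yl]-3-ethenyl-6-hydroxy-4-methyl-6-(prop-1-en-2-yl)cyclohex-2-en-1-one | C=C(C)[C@@]1(O)C[C@](C)(C(C=C)=CC1=O)[C@H](C)[C@@H](O[Si](C)(C)C(C)(C)C)C=C | intermediate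
16 | (4S,6S)-4-[(2S,3S)-3-[(tert-butyldimethylsilyl)oxy]pent-4-en-2-yl]-3-ethenyl-6-hydroxy-6-(3-hydroxyprop-1-en-2-yl)-4-methylcyclohex-2-en-1-one | C=C(CO)[C@@]1(O)C[C@](C)(C(C=C)=CC1=O)[C@H](C)[C@@H](O[Si](C)(C)C(C)(C)C)C=C | intermediate
17 | 2-[(1S,5S)-5-[(2S,3S)-3-[(tert-butyldimethylsilyl)oxy]pent-4-en-2-yl]-4-ethenyl-1-hydroxy-5-methyl-2-oxocyclohex-3-en-1-yl]prop-2-en-1-yl acetate | C=C(COC(C)=O)[C@@]1(O)C[C@](C)(C(C=C)=CC1=O)[C@H](C)[C@@H](O[Si](C)(C)C(C)(C)C)C=C | intermediate
18 | 2-[(1S,5S)-4-ethenyl-1-hydroxy-5-[(2S,3S)-3-hydroxypent-4-en-2-yl]-5-methyl-2-oxocyclohex-3-en-1-yl]prop-2-en-1-yl acetate | C=C(COC(C)=O)[C@@]1(O)C[C@](C)(C(C=C)=CC1=O)[C@H](C)[C@@H](O)C=C | intermediate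
19 | (R)-2-methylbutanoic acid | CC[C@@H](C)C(O)=O | starting material
20 | (R)-2-methylbutan-1-ol | CC[C@@H](C)CO | intermediate
21 | (R)-2-methylbutanal | CC[C@@H](C)C=O | intermediate
22 | (2E,4R)-2,4-dimethylhex-2-enal | CC[C@@H](C)/C=C(\C)C=O | intermediate
23 | ethyl (2E,4E,6R)-4,6-dimethylocta-2,4-dienoate | CCOC(=O)/C=C/C(C)=C/[C@H](C)CC | intermediate
24 | (2E,4E,6R)-4,6-dimethylocta-2,4-dienoic acid | OC(=O)/C=C/C(C)=C/[C@H](C)CC | intermediate
25 | (3S,4S)-4-[(1S,5S)-5-[3-(acetyloxy)prop-1-en-2-yl]-2-ethenyl-5-hydroxy-1-methyl-4-oxocyclohex-2-en-1-yl]pent-1-en-3-yl (2E,4E,6R)-4,6-dimethylocta-2,4-dienoate | C=C(COC(C)=O)[C@@]1(O)C[C@](C)(C(C=C)=CC1=O)[C@H](C)[C@@H](OC(=O)/C=C/C(C)=C/[C@H](C)CC)C=C | intermediate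
26 | (1S,2S,7S,8aS)-7-[3-(acetyloxy)prop-1-en-2-yl]-7-hydroxy-1,8a-dimethyl-6-oxo-1,2,6,7,8,8a-hexahydronaphthalen-2-yl (2E,4E,6R)-4,6-dimethylocta-2,4-dienoate | C=C(COC(C)=O)[C@@]1(O)C[C@]2(C)C(=CC1=O)C=C[C@H](OC(=O)/C=C/C(C)=C/[C@H](C)CC)[C@H]2C | target

**Count and risks**

Total step count: 18. Longest linear sequence: 14 steps (steps 1–12, 17 and 18).

Most likely to fail:

1. Step 2. The tetrasubstituted enolate may not discriminate its two faces well against the allyl complex, or attack may drift to the unsubstituted allyl terminus, so that the C4/C5 pair forms with poor diastereo- or regiocontrol. The fallback sets out from 2. Its lithium enolate is alkylated under palladium catalysis with racemic (E)-pent-3-en-2-yl methyl carbonate and a C2-symmetric trans-1,2-diaminocyclohexane bis(2-diphenylphosphinobenzamide) ligand. The symmetrical 1,3-dimethylallyl unit removes the regiochemical question and the ligand differentiates the two allyl termini. This should give (6S)-3-ethoxy-6-methyl-6-[(2R,3E)-pent-3-en-2-yl]cyclohex-2-en-1-one F1. The same OsO4/NaIO4 cleavage as in step 3, now of the internal alkene, comes back to the route at aldehyde 6.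

2. Step 9. The oxidant may enter on the face of the C5 side chain instead of the methyl face (poor or reversed facial selectivity at C7). The fallback sets out from 11 and reverses the order of bond formation at C7, so that the same facial bias delivers carbon last.
   - α′-Hydroxylation of 11 (KHMDS, then the same oxaziridine) gives (4S,6RS)-4-[(2S,3S)-3-[(tert-butyldimethylsilyl)oxy]pent-4-en-2-yl]-3-ethenyl-6-hydroxy-4-methylcyclohex-2-en-1-one F2.
   - 4-Methoxybenzyl trichloroacetimidate with a catalytic acid gives the ether (4S,6RS)-4-[(2S,3S)-3-[(tert-butyldimethylsilyl)oxy]pent-4-en-2-yl]-3-ethenyl-6-[(4-methoxyphenyl)methoxy]-4-methylcyclohex-2-en-1-one F3.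
   - Its zinc enolate (LDA, ZnCl2) adds to acetone on the side-chain face to give (4S,6S)-4-[(2S,3S)-3-[(tert-butyldimethylsilyl)oxy]pent-4-en-2-yl]-3-ethenyl-6-(2-hydroxypropan-2-yl)-6-[(4-methoxyphenyl)methoxy]-4-methylcyclohex-2-en-1-one F4.
   - Dehydration with (methoxycarbonylsulfamoyl)triethylammonium inner salt can only run towards a methyl group, because C7 is now quaternary, and gives (4S,6S)-4-[(2S,3S)-3-[(tert-butyldimethylsilyl)oxy]pent-4-en-2-yl]-3-ethenyl-6-[(4-methoxyphenyl)methoxy]-4-methyl-6-(prop-1-en-2-yl)cyclohex-2-en-1-one F5.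
   - DDQ in wet CH2Cl2 removes the benzyl ether and comes back to the route at 15.

3. Step 10. The selenium oxidation may stall or over-oxidise to the enal, or attack the other allylic positions (insufficient chemoselectivity). The fallback sets out from 15. Ene-type allylic chlorination with hypochlorous acid (Ca(OCl)2, solid CO2, CH2Cl2/H2O, 0 °C) should give (4S,6S)-4-[(2S,3S)-3-[(tert-butyldimethylsilyl)oxy]pent-4-en-2-yl]-6-(3-chloroprop-1-en-2-yl)-3-ethenyl-6-hydroxy-4-methylcyclohex-2-en-1-one F6. Displacement of the allylic chloride with caesium acetate in DMF comes back to the route at 17 and bypasses 16.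

Further compounds
F1 | step 2 | (6S)-3-ethoxy-6-methyl-6-[(2R,3E)-pent-3-en-2-yl]cyclohex-2-en-1-one | CCOC1=CC(=O)[C@@](C)(CC1)[C@H](C)/C=C/C
F2 | step 9 | (4S,6RS)-4-[(2S,3S)-3-[(tert-butyldimethylsilyl)oxy]pent-4-en-2-yl]-3-ethenyl-6-hydroxy-4-methylcyclohex-2-en-1-one | OC1C[C@](C)(C(C=C)=CC1=O)[C@H](C)[C@@H](O[Si](C)(C)C(C)(C)C)C=C
F3 | step 9 | (4S,6RS)-4-[(2S,3S)-3-[(tert-butyldimethylsilyl)oxy]pent-4-en-2-yl]-3-ethenyl-6-[(4-methoxyphenyl)methoxy]-4-methylcyclohex-2-en-1-one | COc1ccc(COC2C[C@](C)(C(C=C)=CC2=O)[C@H](C)[C@@H](O[Si](C)(C)C(C)(C)C)C=C)cc1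
F4 | step 9 | (4S,6S)-4-[(2S,3S)-3-[(tert-butyldimethylsilyl)oxy]pent-4-en-2-yl]-3-ethenyl-6-(2-hydroxypropan-2-yl)-6-[(4-methoxyphenyl)methoxy]-4-methylcyclohex-2-en-1-one | CC(C)(O)[C@@]1(OCc2ccc(OC)cc2)C[C@](C)(C(C=C)=CC1=O)[C@H](C)[C@@H](O[Si](C)(C)C(C)(C)C)C=C
F5 | step 9 | (4S,6S)-4-[(2S,3S)-3-[(tert-butyldimethylsilyl)oxy]pent-4-en-2-yl]-3-ethenyl-6-[(4-methoxyphenyl)methoxy]-4-methyl-6-(prop-1-en-2-yl)cyclohex-2-en-1-one | C=C(C)[C@@]1(OCc2ccc(OC)cc2)C[C@](C)(C(C=C)=CC1=O)[C@H](C)[C@@H](O[Si](C)(C)C(C)(C)C)C=C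
F6 | step 10 | (4S,6S)-4-[(2S,3S)-3-[(tert-butyldimethylsilyl)oxy]pent-4-en-2-yl]-6-(3-chloroprop-1-en-2-yl)-3-ethenyl-6-hydroxy-4-methylcyclohex-2-en-1-one | C=C(CCl)[C@@]1(O)C[C@](C)(C(C=C)=CC1=O)[C@H](C)[C@@H](O[Si](C)(C)C(C)(C)C)C=C
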